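The chromanone ring C is cut at C3–C4 and at O1–C8a. Ring B then arrives as an enantiopure O1–C2–C3 unit, a 1,3-dinucleophile, and ring A as a C8a–C4a–C4 1,3-dielectrophile: an ortho-fluoro Weinreb benzamide that already carries the C8 side chain. In one flask the β-oxido alkyllithium from an (R)-chlorohydrin acylates the amide (C3–C4) and its alkoxide then displaces the fluoride that the new C4 ketone activates (O1–C8a), closing ring C without touching C2. The side-chain stereocentres come from trans-prenylation of (S)-β-methyl-γ-butyrolactone; a Negishi coupling joins the chain to ring A.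

Key step: step 12

Remark: (S)-β-methyl-γ-butyrolactone, 5-fluororesorcinol and 4-bromoresorcinol are taken as commercial, and kinetic lithiation of a 1-fluoro-3,5-bis(methoxymethoxy)benzene at –78 °C is assumed to occur between F and OMOM.

Step 1
Reactants: 1 (S)-β-methyl-γ-butyrolactone
Product: 3 (3S,4S)-4-methyl-3-(3-methylbut-2-en-1-yl)oxolan-2-one, via lithium enolate 2 (not isolated)
Conditions: LiN(i-Pr)2, THF, –78 °C; prenyl bromide, –78 to –40 °C
Reagents that add atoms: prenyl bromide (1-bromo-3-methylbut-2-ene), CC(C)=CCBr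
Why: Alkylation of a γ-butyrolactone lithium enolate with an allylic bromide, in which the electrophile enters anti to the C4 methyl group, so the new C3 stereocentre should be set trans by substrate control.

Step 2
Reactants: 3 (3S,4S)-4-methyl-3-(3-methylbut-2-en-1-yl)oxolan-2-one
Product: 6 (2S,3S)-4-[(tert-butyldimethylsilyl)oxy]-3-methyl-2-(3-methylbut-2-en-1-yl)butanoic acid, via potassium hydroxy carboxylate 4 (not isolated), via bis-silyl ester ether 5 (not isolated)
Conditions: KOH, MeOH/H2O, rt, evaporate; TBSCl, imidazole, DMF, rt; K2CO3 (cat.), MeOH/THF/H2O, 0 °C; aqueous citric acid work-up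
Reagents that add atoms: potassium hydroxide, [K+].[OH-]; TBSCl, C[Si](C)(Cl)C(C)(C)C
Why: Saponification, persilylation and selective solvolysis of the labile silyl ester is a standard way to turn a lactone into an ω-silyloxy acid, and it differentiates the two chain ends without touching either stereocentre.

Step 3
Reactants: 6 (2S,3S)-4-[(tert-butyldimethylsilyl)oxy]-3-methyl-2-(3-methylbut-2-en-1-yl)butanoic acid
Product: 7 (2S,3S)-4-[(tert-butyldimethylsilyl)oxy]-3-methyl-2-(3-methylbut-2-en-1-yl)butan-1-ol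
Conditions: LiAlH4, Et2O, 0 °C; Rochelle salt work-up
Reagents that add atoms: none
Why: LiAlH4 reduction of a carboxylic acid to the primary alcohol, under which the alkyl TBS ether and the trisubstituted alkene should be inert at 0 °C.

Step 4
Reactants: 7 (2S,3S)-4-[(tert-butyldimethylsilyl)oxy]-3-methyl-2-(3-methylbut-2-en-1-yl)butan-1-ol
Product: 8 tert-butyl{[(2S,3S)-3-(iodomethyl)-2,6-dimethylhept-5-en-1-yl]oxy}dimethylsilane
Conditions: I2, PPh3, imidazole, CH2Cl2, 0 °C to rt
Reagents that add atoms: iodine, II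
Why: Appel-type (Garegg–Samuelsson) iodination converts the primary alcohol into the iodide under neutral conditions that spare the silyl ether and the alkene.

Step 5
Reactants: 9 5-fluororesorcinol (5-fluorobenzene-1,3-diol)
Product: 10 1-fluoro-3,5-bis(methoxymethoxy)benzene
Conditions: MOMCl, i-Pr2NEt, CH2Cl2, 0 °C to rt
Reagents that add atoms: chloromethyl methyl ether (MOMCl), COCCl
Why: O-Alkylation of both phenols installs acid-labile MOM ethers that also serve as directing groups for the two metalations.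

Step 6
Reactants: 10 1-fluoro-3,5-bis(methoxymethoxy)benzene
Product: 12 1-fluoro-2-iodo-3,5-bis(methoxymethoxy)benzene, via aryllithium 11 (not isolated)
Conditions: n-BuLi, THF, –78 °C; I2, –78 °C
Reagents that add atoms: iodine, II
Why: Directed ortho-metalation, in which the C–H flanked by fluorine and OMOM is expected to be the kinetically most acidic site at –78 °C, and iodine traps the aryllithium before LiF can be lost.

Step 7
Reactants: 8 tert-butyl{[(2S,3S)-3-(iodomethyl)-2,6-dimethylhept-5-en-1-yl]oxy}dimethylsilane; 12 1-fluoro-2-iodo-3,5-bis(methoxymethoxy)benzene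
Product: 14 tert-butyl{[(2S,3R)-3-{[2-fluoro-4,6-bis(methoxymethoxy)phenyl]methyl}-2,6-dimethylhept-5-en-1-yl]oxy}dimethylsilane, via alkylzinc iodide 13 (not isolated)
Conditions: Zn dust (activated by TMSCl and 1,2-dibromoethane), DMF, 40 °C; then 12, Pd(OAc)2 (3 mol %), 2-dicyclohexylphosphino-2',6'-dimethoxybiphenyl (SPhos, 6 mol %), THF/DMF, 50 °C
Reagents that add atoms: none
Why: Negishi coupling, in which zinc insertion into the primary iodide leaves the remote stereocentres untouched and the bulky biaryl phosphine on palladium allows coupling of a primary alkylzinc halide with a di-ortho-substituted aryl iodide.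

Step 8
Reactants: 14 tert-butyl{[(2S,3R)-3-{[2-fluoro-4,6-bis(methoxymethoxy)phenyl]methyl}-2,6-dimethylhept-5-en-1-yl]oxy}dimethylsilane
Product: 16 2-fluoro-N-methoxy-4,6-bis(methoxymethoxy)-N-methyl-3-{(2R)-2-[(2S)-1-[(tert-butyldimethylsilyl)oxy]propan-2-yl]-5-methylhex-4-en-1-yl}benzamide, via aryllithium 15 (not isolated)
Conditions: n-BuLi, THF, –78 °C; inverse addition to ClC(O)N(OMe)Me (1.5 equiv), THF, –78 to –40 °C
Reagents that add atoms: N-methoxy-N-methylcarbamoyl chloride, CON(C)C(Cl)=O
Why: A second directed ortho-metalation at the remaining C–H flanked by fluorine and OMOM, followed by acylation of the aryllithium with the carbamoyl chloride, should give the Weinreb amide directly.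

Step 9
Reactants: 17 4-bromoresorcinol (4-bromobenzene-1,3-diol)
Product: 18 1-bromo-2,4-bis(methoxymethoxy)benzene
Conditions: MOMCl, i-Pr2NEt, CH2Cl2, 0 °C to rt
Reagents that add atoms: chloromethyl methyl ether (MOMCl), COCCl
Why: O-Alkylation of both phenols gives the bis-MOM ether needed for the organolithium chemistry and for the final acid deprotection.

Step 10
Reactants: 18 1-bromo-2,4-bis(methoxymethoxy)benzene
Product: 20 2-chloro-1-[2,4-bis(methoxymethoxy)phenyl]ethan-1-one, via aryllithium 19 (not isolated)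
Conditions: n-BuLi, THF, –78 °C; ClCH2C(O)N(OMe)Me, –78 °C; then AcOH, –78 °C
Reagents that add atoms: 2-chloro-N-methoxy-N-methylacetamide, CON(C)C(=O)CCl
Why: Bromine–lithium exchange and Weinreb ketone synthesis, in which the chelated tetrahedral adduct prevents over-addition and leaves the C–Cl bond intact.

Step 11
Reactants: 20 2-chloro-1-[2,4-bis(methoxymethoxy)phenyl]ethan-1-one
Product: 21 (1R)-2-chloro-1-[2,4-bis(methoxymethoxy)phenyl]ethan-1-ol
Conditions: (3aR)-1-methyl-3,3-diphenyltetrahydro-1H,3H-pyrrolo[1,2-c][1,3,2]oxazaborole [(R)-Me-CBS, 0.15 equiv], BH3·SMe2, THF, –20 °C; MeOH quench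
Reagents that add atoms: none
Why: Corey–Bakshi–Shibata reduction, in which the (R)-oxazaborolidine delivers hydride to the face that places aryl as the large and CH2Cl as the small group, which should give the (R)-chlorohydrin by catalyst control.

Step 12
Reactants: 21 (1R)-2-chloro-1-[2,4-bis(methoxymethoxy)phenyl]ethan-1-ol; 16 2-fluoro-N-methoxy-4,6-bis(methoxymethoxy)-N-methyl-3-{(2R)-2-[(2S)-1-[(tert-butyldimethylsilyl)oxy]propan-2-yl]-5-methylhex-4-en-1-yl}benzamide
Product: 24 (2S)-2-[2,4-bis(methoxymethoxy)phenyl]-5,7-bis(methoxymethoxy)-8-{(2R)-2-[(2S)-1-[(tert-butyldimethylsilyl)oxy]propan-2-yl]-5-methylhex-4-en-1-yl}-2,3-dihydro-4H-chromen-4-one, via β-oxido alkyllithium 22 (not isolated), via β-hydroxy ketone 23 (not isolated)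
Conditions: 21 (1.8 equiv), n-BuLi (1 equiv per 21), THF, –78 °C; lithium naphthalenide LiC10H8 (2 equiv per 21, no excess), –78 °C; 16 (1 equiv), –78 to –50 °C; AcOH, –78 °C to rt; K2CO3, DMF, 40 °C, same flask
Reagents that add atoms: none
Why: n-BuLi deprotonates the hydroxyl of 21, reductive lithiation of the C–Cl bond by LiC10H8 gives the β-oxido alkyllithium 22 (lithium oxide is too poor a leaving group for β-elimination at –78 °C), its carbon adds to the Weinreb amide 16 to give a chelated tetrahedral adduct (C3–C4 formed, no over-addition), acetic acid releases β-hydroxy ketone 23, and K2CO3 then promotes addition–elimination of the C2 oxygen at C8a with loss of fluoride (O1–C8a formed). The closest known reaction types are the Weinreb ketone synthesis with chlorohydrin-derived β-oxido organolithiums and the base-mediated intramolecular SNAr of ortho-fluoroaryl ketones used for chromanones and xanthones. Ring C, the only ring formed, closes by a 6-exo attack of O1 on C8a through a Meisenheimer intermediate stabilised by the ortho C4 carbonyl. No new stereocentre is created, because C2 is carried over from 21 with neither its C–O nor its C–H bond broken, so that (R)-21 maps onto (2S)-24 only through a change of CIP priorities. The step needs C- rather than O-acylation, which the inertness of Weinreb amides towards lithium alkoxides secures, and ring closure faster than retro-aldol cleavage or dehydration of 23, which the ortho-carbonyl activation, the position of fluorine meta to both OMOM donors and the mild carbonate base should secure. The single fluorine makes the site of O-arylation unambiguous, and the TBS ether keeps the side-chain oxygen from competing.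

Step 13
Reactants: 24 (2S)-2-[2,4-bis(methoxymethoxy)phenyl]-5,7-bis(methoxymethoxy)-8-{(2R)-2-[(2S)-1-[(tert-butyldimethylsilyl)oxy]propan-2-yl]-5-methylhex-4-en-1-yl}-2,3-dihydro-4H-chromen-4-one
Product: 25 (2S)-2-(2,4-dihydroxyphenyl)-5,7-dihydroxy-8-{(2R)-2-[(2S)-1-hydroxypropan-2-yl]-5-methylhex-4-en-1-yl}-2,3-dihydro-4H-chromen-4-one (CNP0262638.1)
Conditions: HCl (3 M in MeOH), THF, 40 °C
Reagents that add atoms: none
Why: Acid-catalysed acetal exchange in methanol should remove the four aryl MOM ethers and the primary TBS ether in one operation, and because no base is present the flavanone is not exposed to ring opening through its enolate.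

Compound list
1 | (S)-β-methyl-γ-butyrolactone [(4S)-4-methyloxolan-2-one] | O=C1C[C@H](C)CO1 | starting material
2 | lithium enolate of 1 | [Li]OC1=C[C@H](C)CO1 | intermediate
3 | (3S,4S)-4-methyl-3-(3-methylbut-2-en-1-yl)oxolan-2-one | CC(C)=CC[C@H](C1=O)[C@H](C)CO1 | intermediate
4 | potassium (2S,3S)-4-hydroxy-3-methyl-2-(3-methylbut-2-en-1-yl)butanoate | CC(C)=CC[C@H](C(=O)[O-])[C@H](C)CO.[K+] | intermediate
5 | tert-butyldimethylsilyl (2S,3S)-4-[(tert-butyldimethylsilyl)oxy]-3-methyl-2-(3-methylbut-2-en-1-yl)butanoate | CC(C)=CC[C@H](C(=O)O[Si](C)(C)C(C)(C)C)[C@H](C)CO[Si](C)(C)C(C)(C)C | intermediate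
6 | (2S,3S)-4-[(tert-butyldimethylsilyl)oxy]-3-methyl-2-(3-methylbut-2-en-1-yl)butanoic acid | CC(C)=CC[C@H](C(=O)O)[C@H](C)CO[Si](C)(C)C(C)(C)C | intermediate
7 | (2S,3S)-4-[(tert-butyldimethylsilyl)oxy]-3-methyl-2-(3-methylbut-2-en-1-yl)butan-1-ol | CC(C)=CC[C@H](CO)[C@H](C)CO[Si](C)(C)C(C)(C)C | intermediate
8 | tert-butyl{[(2S,3S)-3-(iodomethyl)-2,6-dimethylhept-5-en-1-yl]oxy}dimethylsilane | CC(C)=CC[C@H](CI)[C@H](C)CO[Si](C)(C)C(C)(C)C | intermediate
9 | 5-fluororesorcinol | Oc1cc(O)cc(F)c1 | starting material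
10 | 1-fluoro-3,5-bis(methoxymethoxy)benzene | COCOc1cc(F)cc(OCOC)c1 | intermediate
11 | [2-fluoro-4,6-bis(methoxymethoxy)phenyl]lithium | COCOc1cc(F)c([Li])c(OCOC)c1 | intermediate
12 | 1-fluoro-2-iodo-3,5-bis(methoxymethoxy)benzene | COCOc1cc(F)c(I)c(OCOC)c1 | intermediate
13 | {(2S,3S)-4-[(tert-butyldimethylsilyl)oxy]-3-methyl-2-(3-methylbut-2-en-1-yl)butyl}zinc iodide | CC(C)=CC[C@H](C[Zn]I)[C@H](C)CO[Si](C)(C)C(C)(C)C | intermediate
14 | tert-butyl{[(2S,3R)-3-{[2-fluoro-4,6-bis(methoxymethoxy)phenyl]methyl}-2,6-dimethylhept-5-en-1-yl]oxy}dimethylsilane | CC(C)=CC[C@H](Cc1c(F)cc(OCOC)cc1OCOC)[C@H](C)CO[Si](C)(C)C(C)(C)C | intermediate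
15 | 3-lithio derivative of 14 (lithium between F and OMOM) | CC(C)=CC[C@H](Cc1c(F)c([Li])c(OCOC)cc1OCOC)[C@H](C)CO[Si](C)(C)C(C)(C)C | intermediate
16 | 2-fluoro-N-methoxy-4,6-bis(methoxymethoxy)-N-methyl-3-{(2R)-2-[(2S)-1-[(tert-butyldimethylsilyl)oxy]propan-2-yl]-5-methylhex-4-en-1-yl}benzamide | CC(C)=CC[C@H](Cc1c(F)c(C(=O)N(C)OC)c(OCOC)cc1OCOC)[C@H](C)CO[Si](C)(C)C(C)(C)C | intermediate
17 | 4-bromoresorcinol | Oc1ccc(Br)c(O)c1 | starting material
18 | 1-bromo-2,4-bis(methoxymethoxy)benzene | COCOc1ccc(Br)c(OCOC)c1 | intermediate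
19 | [2,4-bis(methoxymethoxy)phenyl]lithium | COCOc1ccc([Li])c(OCOC)c1 | intermediate
20 | 2-chloro-1-[2,4-bis(methoxymethoxy)phenyl]ethan-1-one | COCOc1ccc(C(=O)CCl)c(OCOC)c1 | intermediate
21 | (1R)-2-chloro-1-[2,4-bis(methoxymethoxy)phenyl]ethan-1-ol | O[C@H](c1ccc(OCOC)cc1OCOC)CCl | intermediate
22 | lithium (1S)-2-lithio-1-[2,4-bis(methoxymethoxy)phenyl]ethan-1-olate (same spatial arrangement as 21) | [Li]C[C@H](O[Li])c1ccc(OCOC)cc1OCOC | intermediate
23 | (3S)-3-[2,4-bis(methoxymethoxy)phenyl]-1-[2-fluoro-4,6-bis(methoxymethoxy)-3-{(2R)-2-[(2S)-1-[(tert-butyldimethylsilyl)oxy]propan-2-yl]-5-methylhex-4-en-1-yl}phenyl]-3-hydroxypropan-1-one | CC(C)=CC[C@H](Cc1c(F)c(C(=O)C[C@H](O)c2ccc(OCOC)cc2OCOC)c(OCOC)cc1OCOC)[C@H](C)CO[Si](C)(C)C(C)(C)C | intermediate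
24 | (2S)-2-[2,4-bis(methoxymethoxy)phenyl]-5,7-bis(methoxymethoxy)-8-{(2R)-2-[(2S)-1-[(tert-butyldimethylsilyl)oxy]propan-2-yl]-5-methylhex-4-en-1-yl}-2,3-dihydro-4H-chromen-4-one | CC(C)=CC[C@H](Cc1c(OCOC)cc(OCOC)c2c1O[C@H](c1ccc(OCOC)cc1OCOC)CC2=O)[C@H](C)CO[Si](C)(C)C(C)(C)C | intermediate
25 | (2S)-2-(2,4-dihydroxyphenyl)-5,7-dihydroxy-8-{(2R)-2-[(2S)-1-hydroxypropan-2-yl]-5-methylhex-4-en-1-yl}-2,3-dihydro-4H-chromen-4-one | CC(C)=CC[C@H](Cc1c(O)cc(O)c2c1O[C@H](c1ccc(O)cc1O)CC2=O)[C@H](C)CO | target

Total step count: 13. Longest linear sequence: 8 steps (steps 1, 2, 3, 4, 7, 8, 12, 13).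

Steps most likely to fail

1. Step 12. What may go wrong: β-elimination of 22 to the styrene before it adds to the hindered amide; retro-aldol cleavage or dehydration of 23 under base, which would erode the C2 configuration or divert material to a chalcone; base-induced ring opening of 24 through its enolate. The fallback works at the aldehyde oxidation level, so that no carbonyl is present while the alkoxide is basic. It sets out from 16 and 21. Reduction of 16 with i-Bu2AlH (THF, –78 °C) should give 2-fluoro-4,6-bis(methoxymethoxy)-3-{(2R)-2-[(2S)-1-[(tert-butyldimethylsilyl)oxy]propan-2-yl]-5-methylhex-4-en-1-yl}benzaldehyde F1, which is far more reactive than the amide. F1 should add 22 (made from 21 as in step 12) at –78 °C to give the 1,3-diol F2 as a mixture of epimers at the ring A carbinol. KOt-Bu in THF/DMPU at 60 °C should then close the aryl ether by SNAr of the ring B alkoxide on the fluoroarene, giving the chroman-4-ol F3. Oxidation of the ring A carbinol with Dess–Martin periodinane (NaHCO3, CH2Cl2) comes back to the route at 24.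

2. Step 8 (the same concern applies to step 6). What may go wrong: leakage of the metalation to the C–H between the two OMOM groups, and loss of LiF from the ortho-fluoro aryllithium to an aryne. The fallback replaces both metalations by electrophilic substitution and sets out from 10. NBS (2 equiv, MeCN, 0 °C) should brominate para to each OMOM group, that is at both positions ortho to fluorine, giving the symmetric 2,4-dibromo-3-fluoro-1,5-bis(methoxymethoxy)benzene F4. Negishi mono-coupling of F4 (in excess) with alkylzinc 13 under the conditions of step 7 should give the mono-alkylated bromide F5. Bromine–lithium exchange (n-BuLi, THF, –78 °C) and inverse addition to ClC(O)N(OMe)Me comes back to the route at 16.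

3. Step 13. What may go wrong: acid-promoted heterolysis of the benzylic C2–O1 bond next to the electron-rich ring B, which would racemise C2, and Markovnikov addition of methanol or HCl to the trisubstituted alkene. The fallback deprotects in two aprotic stages and sets out from 24. HF·pyridine (THF/pyridine, 0 °C) should remove the silyl group to give the tetra-MOM alcohol F6. ZnBr2 with n-PrSH (CH2Cl2, 0 °C) should then cleave the four aryl MOM ethers within minutes by Lewis-acid activation and thiol capture, coming back to the route at 25.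

Further compounds
F1 | step 12 | 2-fluoro-4,6-bis(methoxymethoxy)-3-{(2R)-2-[(2S)-1-[(tert-butyldimethylsilyl)oxy]propan-2-yl]-5-methylhex-4-en-1-yl}benzaldehyde | CC(C)=CC[C@H](Cc1c(F)c(C=O)c(OCOC)cc1OCOC)[C@H](C)CO[Si](C)(C)C(C)(C)C
F2 | step 12 | (1S)-1-[2,4-bis(methoxymethoxy)phenyl]-3-[2-fluoro-4,6-bis(methoxymethoxy)-3-{(2R)-2-[(2S)-1-[(tert-butyldimethylsilyl)oxy]propan-2-yl]-5-methylhex-4-en-1-yl}phenyl]propane-1,3-diol (epimers at C3) | CC(C)=CC[C@H](Cc1c(F)c(C(O)C[C@H](O)c2ccc(OCOC)cc2OCOC)c(OCOC)cc1OCOC)[C@H](C)CO[Si](C)(C)C(C)(C)C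
F3 | step 12 | (2S)-2-[2,4-bis(methoxymethoxy)phenyl]-5,7-bis(methoxymethoxy)-8-{(2R)-2-[(2S)-1-[(tert-butyldimethylsilyl)oxy]propan-2-yl]-5-methylhex-4-en-1-yl}-3,4-dihydro-2H-chromen-4-ol (epimers at C4) | CC(C)=CC[C@H](Cc1c(OCOC)cc(OCOC)c2c1O[C@H](c1ccc(OCOC)cc1OCOC)CC2O)[C@H](C)CO[Si](C)(C)C(C)(C)C
F4 | step 8 | 2,4-dibromo-3-fluoro-1,5-bis(methoxymethoxy)benzene | COCOc1cc(OCOC)c(Br)c(F)c1Br
F5 | step 8 | tert-butyl{[(2S,3R)-3-{[3-bromo-2-fluoro-4,6-bis(methoxymethoxy)phenyl]methyl}-2,6-dimethylhept-5-en-1-yl]oxy}dimethylsilane | CC(C)=CC[C@H](Cc1c(F)c(Br)c(OCOC)cc1OCOC)[C@H](C)CO[Si](C)(C)C(C)(C)C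
F6 | step 13 | (2S)-2-[2,4-bis(methoxymethoxy)phenyl]-8-{(2R)-2-[(2S)-1-hydroxypropan-2-yl]-5-methylhex-4-en-1-yl}-5,7-bis(methoxymethoxy)-2,3-dihydro-4H-chromen-4-one | CC(C)=CC[C@H](Cc1c(OCOC)cc(OCOC)c2c1O[C@H](c1ccc(OCOC)cc1OCOC)CC2=O)[C@H](C)CO
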